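Take the easy step first: starting material disappears steadily, and the noon run shows how fast.

- noon: starting material 0.031 M; solid reagent 0.90 equiv; capture agent 3.1 mM; free catalyst 1 mol%; run made earlier
- flask: starting material 0.031 M; solid reagent 0.900 equiv; capture agent 1.55 mM; free catalyst 1 mol%; time 6.0 h

noon run (percent of the starting material charged)

| time / min | product / % | starting material / % |
|---|---|---|
| 10.0 | 0 | 87.5 |
| 25.0 | 1.4 | 72.8 |
| 50.0 | 1.2 | 57.1 |
| 80.0 | 5.7 | 42.6 |
| 120 | 10.2 | 30.2 |

(each reading ± 0.5 percentage points)

- solid, in amounts per volume of the solution: solid reagent
- the analysis behind the earlier runs scatters by 0.5 percentage points, standard deviation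
- at the start none of the solid reagent is in solution
- no earlier run changes the charge of capture agent; that part of a forecast is a guess

- east: doubling the dissolution coefficient of the solid reagent, all else as stated
- north: doubling the amount of free catalyst, all else as stated
- north-east: doubling the solubility of the solid reagent, all else as stated

- amount of product at 6.0 h, in percent of the starting material charged
- the change that raises the amount of product at 6.0 h, in percent of the starting material charged most ("none" if none brings more than 2 percentage points) (east / north / north-east / none)
- amount of product at 6.0 h, in percent of the starting material charged, after north-east

Treat the last noon stretch as pseudo-first-order: c(starting material) falls at 0.00860 min⁻¹, while product gains 0.00112 min⁻¹ of the charge. Divide loss by gain. Above one, something in between fills; below one, it empties. That stretch of the noon run gives 2.76.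

Now hold the product pace and let the loss decay. Carried over to the flask, this puts starting material at 6.0 h near 3.83% by my estimate, and the ratio down at 0.293, the hand-over number: loss of starting material over gain of product at the asked time. So this flask should be emptying its store, and I reckon 37.2% product, with 59.0% still in between. Is one number enough? No. The pace rests on two readings with a scatter of 0.5 percentage points, the capture agent is a guess, and the number ranks no change.

The forecast says 40%, above mine, then north-east as best, reaching 58%, and holds: “Extra catalyst only speeds the early step, which is not limiting.”

The flask gives 42.6%.

free catalyst + open intermediate ⇌ catalyst intermediate (K = 52.0 L mol⁻¹, k = 52.0 L mol⁻¹ min⁻¹); partner + catalyst intermediate → free catalyst + product (k = 20.0 L mol⁻¹ min⁻¹); starting material + free catalyst → free catalyst + open intermediate (k = 47.0 L mol⁻¹ min⁻¹); solid reagent ⇌ partner, rate k4*(cs4 - [partner]) while solid is left; crystals form when [partner] > cs4 (solubility = 19.0 mM, k = 0.0240 min⁻¹); open intermediate + capture agent → trapped intermediate (k = 0.590 L mol⁻¹ min⁻¹) North adds 23 points, the most, while north-east adds 4.9 points, reaching 47.5%; partner stood at 89.7% of saturation at 3.00 h. Set the hand-over number 0.293 beside the computed 0.303, making over using up of open intermediate, each step net, at 6.00 h.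

Read the same flask at 10 h: with the product pace still held, the number decays to 0.0372, so by this estimate starting material should replace hardly any of what product takes, and the store should shrink. Computed, open intermediate falls from 48.5% to 32.8% as product reaches 61.6%.

Readings and results stem from a simulated flask from invented constants; the scatter is artificial.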